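Readings and results are simulated with made-up constants; the scatter is artificial.

Temperature is what separates these flasks, and the excess asked for is (left − right)/(left + right) of the two products.

the same everywhere: gas 20 mM (held)
- south-east: left-handed substrate 0.10 M; right-handed substrate 0.10 M; temperature −30 °C; run made earlier
- north-west: left-handed substrate 0.15 M; right-handed substrate 0.15 M; temperature 10 °C; run made earlier
- red: left-handed substrate 0.20 M; right-handed substrate 0.20 M; temperature −25 °C; time 50 min
- amber: left-handed substrate 0.20 M; right-handed substrate 0.20 M; temperature 35 °C; time 50 min
- ochre: left-handed substrate 0.20 M; right-handed substrate 0.20 M; temperature 45 °C; time 50 min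
- grey: left-handed substrate 0.20 M; right-handed substrate 0.20 M; temperature 20 °C; time 50 min
- teal: left-handed substrate 0.20 M; right-handed substrate 0.20 M; temperature 5 °C; time 50 min

| run | time / min | left-handed product / % | right-handed product / % |
|---|---|---|---|
| south-east | 30.0 | 9.1 | 4.3 |
| south-east | 60.0 | 16.9 | 5.6 |
| south-east | 120 | 26.2 | 13.5 |
| south-east | 150 | 31.1 | 15.1 |
| south-east | 180 | 34.1 | 17.9 |
| south-east | 240 | 38.6 | 21.8 |
| north-west | 2.50 | 7.4 | 4.3 |
| north-west | 8.00 | 15.7 | 12.2 |
| north-west | 15.0 | 22.5 | 16.5 |
| north-west | 20.0 | 25.5 | 18.3 |
| north-west | 30.0 | 28.0 | 17.8 |
| north-west | 40.0 | 28.3 | 20.5 |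

(readings scatter by 1 percentage point)

- partner is single-handed; left-handed substrate and right-handed substrate are mirror images of each other, charged as a racemate, each of them at the stated concentration
- at the start none of partner is dissolved
- what was read earlier has a scatter of 1 percentage point, one standard deviation
- reactions considered so far: partner + left-handed substrate -> left-handed product; partner + right-handed substrate -> right-handed product; left-handed substrate <-> achiral form; right-handed substrate <-> achiral form; achiral form -> side product; gas <-> partner
- the handed part of partner does not stay in what it makes, so the products of the two hands are mirror images too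

1. ranking by excess of left-handed product over right-handed product, from high to low, at 50 min (red / amber / ochre / grey / teal)
2. the excess of left-handed product over right-handed product of the flask you put first, at 50 min
3. the excess of left-handed product over right-handed product of the flask you put last, at 50 min

Which concentration sets the order of the rate? I take it to be the partner. I assume that gas holds it near its saturation level, 0.100 of one substrate's charge. On that assumption each substrate falls pseudo-first-order. It is an assumption and not a reading, since the runs report the two products and not the partner. I define the selectivity factor s as the log of what remains of the left-handed substrate over the same log for the right-handed, and I take what remains from the products. Partner cancels from this ratio so far as the partner steps are what use up the substrates. But each hand also has a way to the achiral form, so I treat s as an apparent value.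

I read s as 2.58 in the south-east run and 1.49 in the north-west run. Together these readings give 7.84 kJ mol⁻¹ as the apparent gap between the activation energies of the two hands.

My bench rule says the excess is s less one, over s plus one. It assumes the two substrates stand equal. In the south-east run the rule gives 44.1%, but the last reading shows 27.8%. By the products, left-handed substrate there stands at 0.404 of right-handed, and that is the border.

For red I reckon s = 2.39, so an excess of 41.0%. For ochre I reckon s = 1.03, so an excess of 1.72%. The gap makes s lower in ochre than in red, so I rank from coldest to warmest.

The forecast gives red > teal > grey > amber > ochre, with 34% and 9%: “Assuming that trend holds beyond the measured range, the excess falls steadily with temperature.” My order is the same, but my two numbers differ from it.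

The flasks give red > teal > grey > amber > ochre, with 38.8% for red and 0.0132% for ochre.

    partner + left-handed substrate → left-handed product (k = 0.0620 L mol⁻¹ s⁻¹, Ea = 37.0 kJ mol⁻¹)
    partner + right-handed substrate → right-handed product (k = 0.0380 L mol⁻¹ s⁻¹, Ea = 46.0 kJ mol⁻¹)
    left-handed substrate ⇌ achiral form (K = 0.110, k = 0.00280 s⁻¹, Ea = 77.0 kJ mol⁻¹, ΔH = −50.0 kJ mol⁻¹)
    right-handed substrate ⇌ achiral form (K = 0.110, k = 0.00280 s⁻¹, Ea = 77.0 kJ mol⁻¹, ΔH = −50.0 kJ mol⁻¹)
    achiral form → side product (k = 0.0200 s⁻¹, Ea = 76.0 kJ mol⁻¹)
    gas ⇌ partner, rate k6*(csat - [partner]) (kL = 0.0320 s⁻¹)
    (constants at 5 °C)

In red, both partner steps are still running at 50.0 min, with partner at 0.0191 M and 26.4% and 35.9% of the whole charge left as left-handed and right-handed substrate. In ochre, the substrates stand at 0% and 0% by 25.0 min, with 18.4% and 18.4% in the two products and 63.1% in side product. On the neighbour of red at −40 °C, the gap gives s = 3.05, so 50.6%. That flask computes to 53.1%.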